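**Strategy**

Everything rests on cutting the bond between the homoallylic CH2 of the polyprenyl chain and the alkene carbon that carries the internal CH2OH. The feature exploited is that O1 of the butenolide ring, on C5, lies homoallylic to this alkene and its arm is cis to the CH2OH group: O1–C5–CH2–CH=C is a ring-opened 2,3-dihydrofuran. In the key step a 5-lithio-2,3-dihydrofuran, whose C2 stereocentre carries a ketal-masked hydroxyketone, meets the homoallylic organocopper of the ω-silyloxy homofarnesyl iodide. A 1,2-metalate rearrangement forms the bond, opens the ring, fixes the alkene geometry and frees the future lactone oxygen, and ClCH2OSi(i-Pr)3 caps the alkenylcopper. A ketene-ylide cascade then closes the butenolide.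

Key step: step 13

Assumption: 2,2-dimethoxypropane-1,3-diol and (triisopropylsiloxy)methyl chloride are taken as catalogue reagents, and the sense of induction in step 11 is assigned by analogy, the catalyst enantiomer being the one that delivers (R)-15.

**Left fragment (steps 1–8)**

Step 1
Reactants: 1 (2E,6E)-farnesol
Product: 2 (2E,6E)-farnesyl acetate
Conditions: Ac2O, pyridine, DMAP (cat.), CH2Cl2, 0 °C to rt
Reagents that add atoms: acetic anhydride, CC(=O)OC(C)=O
Why: Nucleophile-catalysed O-acetylation (esterification) of the primary allylic alcohol, which also deactivates the 2,3-alkene toward the following allylic oxidation.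

Step 2
Reactants: 2 (2E,6E)-farnesyl acetate
Product: 3 (2E,6E,10E)-12-hydroxy-3,7,11-trimethyldodeca-2,6,10-trien-1-yl acetate
Conditions: SeO2 (cat.), t-BuOOH, salicylic acid (cat.), CH2Cl2, 0 °C to rt
Reagents that add atoms: tert-butyl hydroperoxide, CC(C)(C)OO
Why: Catalytic SeO2 allylic oxidation (Riley oxidation; ene reaction then [2,3]-sigmatropic shift) should attack the E-methyl group of the most electron-rich, terminal trisubstituted alkene and give the (E)-allylic alcohol.

Step 3
Reactants: 3 (2E,6E,10E)-12-hydroxy-3,7,11-trimethyldodeca-2,6,10-trien-1-yl acetate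
Product: 4 (2E,6E,10E)-12-(tert-butyldimethylsilyloxy)-3,7,11-trimethyldodeca-2,6,10-trien-1-yl acetate
Conditions: TBSCl, imidazole, DMF, 0 °C to rt
Reagents that add atoms: tert-butyldimethylsilyl chloride, CC(C)(C)[Si](C)(C)Cl
Why: Imidazole-promoted O-silylation of the primary allylic alcohol gives an ether that should survive base, ylide, borane and organolithium chemistry.

Step 4
Reactants: 4 (2E,6E,10E)-12-(tert-butyldimethylsilyloxy)-3,7,11-trimethyldodeca-2,6,10-trien-1-yl acetate
Product: 5 (2E,6E,10E)-12-(tert-butyldimethylsilyloxy)-3,7,11-trimethyldodeca-2,6,10-trien-1-ol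
Conditions: K2CO3, MeOH, rt
Reagents that add atoms: none
Why: Base-catalysed transesterification (methanolysis) removes the acetate while the primary silyl ether is stable to carbonate in methanol.

Step 5
Reactants: 5 (2E,6E,10E)-12-(tert-butyldimethylsilyloxy)-3,7,11-trimethyldodeca-2,6,10-trien-1-ol
Product: 6 (2E,6E,10E)-12-(tert-butyldimethylsilyloxy)-3,7,11-trimethyldodeca-2,6,10-trienal
Conditions: Dess–Martin periodinane, pyridine, CH2Cl2, 0 °C to rt
Reagents that add atoms: none
Why: Dess–Martin oxidation of the allylic alcohol under buffered, non-isomerising conditions should give the (E)-enal.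

Step 6
Reactants: 6 (2E,6E,10E)-12-(tert-butyldimethylsilyloxy)-3,7,11-trimethyldodeca-2,6,10-trienal
Product: 7 tert-butyldimethylsilyl ether of (2E,6E,10E)-2,6,10-trimethyltrideca-2,6,10,12-tetraen-1-ol
Conditions: Ph3PCH3Br, KOtBu, THF, 0 °C to rt
Reagents that add atoms: methyltriphenylphosphonium bromide, C[P+](c1ccccc1)(c1ccccc1)c1ccccc1.[Br-]
Why: Wittig methylenation of the enal with the non-stabilised ylide adds the terminal CH2 and leaves the existing alkene geometries untouched.

Step 7
Reactants: 7 tert-butyldimethylsilyl ether of (2E,6E,10E)-2,6,10-trimethyltrideca-2,6,10,12-tetraen-1-ol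
Product: 9 (3E,7E,11E)-13-(tert-butyldimethylsilyloxy)-4,8,12-trimethyltrideca-3,7,11-trien-1-ol, via B-alkyl-9-BBN adduct 8 (not isolated)
Conditions: 9-BBN, THF, 0 °C to rt; then NaOH, H2O2, 0 °C
Reagents that add atoms: hydrogen peroxide, OO (oxygen of 9); 9-BBN, B1C2CCCC1CCC2 (boron unit of intermediate 8 only)
Why: Hydroboration–oxidation with the bulky borane should select the monosubstituted terminal alkene of the diene over all trisubstituted alkenes and place oxygen at the terminal carbon (anti-Markovnikov).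

Step 8
Reactants: 9 (3E,7E,11E)-13-(tert-butyldimethylsilyloxy)-4,8,12-trimethyltrideca-3,7,11-trien-1-ol
Product: 10 (3E,7E,11E)-13-(tert-butyldimethylsilyloxy)-1-iodo-4,8,12-trimethyltrideca-3,7,11-triene
Conditions: I2, PPh3, imidazole, CH2Cl2, 0 °C to rt
Reagents that add atoms: iodine, [I][I]
Why: Appel-type iodination converts the primary homoallylic alcohol into the iodide by SN2 displacement of the alkoxyphosphonium ion, with imidazole buffering the silyl ether.

**Dihydrofuran fragment (steps 9–12)**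

Step 9
Reactants: 11 2,2-dimethoxypropane-1,3-diol
Product: 12 3-(tert-butyldimethylsilyloxy)-2,2-dimethoxypropan-1-ol
Conditions: NaH (1 equiv), THF, 0 °C; TBSCl (1 equiv), rt
Reagents that add atoms: tert-butyldimethylsilyl chloride, CC(C)(C)[Si](C)(C)Cl
Why: Monosilylation of the symmetric diol through its monosodium alkoxide (O-silylation) should stop at the mono-ether.

Step 10
Reactants: 12 3-(tert-butyldimethylsilyloxy)-2,2-dimethoxypropan-1-ol
Product: 13 3-(tert-butyldimethylsilyloxy)-2,2-dimethoxypropanal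
Conditions: Dess–Martin periodinane, pyridine, CH2Cl2, rt
Reagents that add atoms: none
Why: Buffered Dess–Martin oxidation of the neopentyl-type primary alcohol gives the non-enolisable aldehyde without endangering the ketal.

Step 11
Reactants: 13 3-(tert-butyldimethylsilyloxy)-2,2-dimethoxypropanal
Product: 15 (3R)-1-(tert-butyldimethylsilyloxy)-2,2-dimethoxyhex-5-yn-3-ol, via homopropargylic pinacol borate 14 (not isolated)
Conditions: allenylboronic acid pinacol ester, (R)-TRIP [3,3′-bis(2,4,6-triisopropylphenyl)-1,1′-binaphthyl-2,2′-diyl hydrogen phosphate] (10 mol %), 4 Å MS, toluene, −20 °C; aqueous work-up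
Reagents that add atoms: allenylboronic acid pinacol ester, C=C=CB1OC(C)(C)C(C)(C)O1 (propargyl carbons of 15; the boryl group stays only in intermediate 14)
Why: Chiral phosphoric acid-catalysed allenylboration (SE2′ propargylation through a six-membered cyclic transition state) should set the (R)-carbinol centre, since the acid hydrogen-bonds to a boronate oxygen and shields one aldehyde face.

Step 12
Reactants: 15 (3R)-1-(tert-butyldimethylsilyloxy)-2,2-dimethoxyhex-5-yn-3-ol
Product: 16 (2R)-2-[2-(tert-butyldimethylsilyloxy)-1,1-dimethoxyethyl]-2,3-dihydrofuran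
Conditions: Mo(CO)6 (cat.), Et3N, Et2O, hν (350 nm), rt
Reagents that add atoms: none
Why: Alkynol cycloisomerisation, in which photogenerated Et3N–Mo(CO)5 turns the terminal alkyne into a molybdenum vinylidene that the hydroxyl attacks at the metal-bound carbon (overall 5-endo closure), should give the 2,3-dihydrofuran without touching the carbinol stereocentre.

**Fragment union and endgame (steps 13–16)**

Step 13
Reactants: 10 (3E,7E,11E)-13-(tert-butyldimethylsilyloxy)-1-iodo-4,8,12-trimethyltrideca-3,7,11-triene; 16 (2R)-2-[2-(tert-butyldimethylsilyloxy)-1,1-dimethoxyethyl]-2,3-dihydrofuran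
Product: 21 (3R,5Z,9E,13E,17E)-1,19-bis(tert-butyldimethylsilyloxy)-2,2-dimethoxy-10,14,18-trimethyl-6-[(triisopropylsilyloxy)methyl]nonadeca-5,9,13,17-tetraen-3-ol, via homoallylic alkyllithium 17 (not isolated), via 5-lithiodihydrofuran 18 (not isolated), via lithium alkyl(alkenyl)cuprate 19 (not isolated), via ring-opened alkenylcopper alkoxide 20 (not isolated)
Conditions: 10, t-BuLi (2.1 equiv), Et2O, −78 °C; CuBr·SMe2 (1.0 equiv), Me2S, −78 to −40 °C; then 18 [from 16 (1.2 equiv), t-BuLi, THF, −78 to 0 °C], −78 °C to rt; then ClCH2OSi(i-Pr)3 (1.3 equiv), −40 to 0 °C; aq. NH4Cl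
Reagents that add atoms: (triisopropylsiloxy)methyl chloride, ClCO[Si](C(C)C)(C(C)C)C(C)C; t-BuLi, [Li]C(C)(C)C (lithium of 17, 18 only); CuBr·SMe2, Br[Cu].CSC (copper of 19, 20 only)
Why: Iodine–lithium exchange on 10 and transmetalation to copper give the homoallylic organocopper, which combines with the α-lithiated enol ether 18 to the mixed cuprate 19; on warming, the alkyl group migrates from copper to the metal-bearing sp2 carbon anti to the ring C–O bond (1,2-metalate rearrangement with inversion at the carbenoid carbon), expelling the ring oxygen as the alkoxide of 20, whose carbon–copper bond is then alkylated with retention by the α-chloro ether. The closest known reaction type is the 1,2-metalate rearrangement of cuprates of 5-lithio-2,3-dihydrofuran with homoallylic organocopper reagents followed by alkylation with MeI, used to build trisubstituted isoprenoid alkenes. No ring is closed; the dihydrofuran ring is opened. No stereocentre is created: C2 of 16 is not involved and becomes C3 of 21 unchanged, while the alkene geometry is dictated by the ring, which holds O1 and C3 cis, so that after inversion the migrated chain is trans and the copper (then CH2OSi(i-Pr)3) cis to the carbinol arm. The step needs transfer of the alkyl and not the alkenyl ligand, which the leaving group on the carbenoid carbon ensures, and C- over O-alkylation by the chloro ether, which the soft alkenylcopper at low temperature should win against the hindered, aggregated lithium alkoxide beside the quaternary ketal carbon.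

Step 14
Reactants: 21 (3R,5Z,9E,13E,17E)-1,19-bis(tert-butyldimethylsilyloxy)-2,2-dimethoxy-10,14,18-trimethyl-6-[(triisopropylsilyloxy)methyl]nonadeca-5,9,13,17-tetraen-3-ol
Product: 22 (3R,5Z,9E,13E,17E)-1,19-bis(tert-butyldimethylsilyloxy)-3-hydroxy-10,14,18-trimethyl-6-[(triisopropylsilyloxy)methyl]nonadeca-5,9,13,17-tetraen-2-one
Conditions: PPTS (cat.), acetone/H2O (10:1), 45 °C
Reagents that add atoms: water, O
Why: Acid-catalysed ketal hydrolysis through the oxocarbenium ion should unmask the ketone, the weak pyridinium acid in wet acetone being chosen to spare the primary silyl ethers, the trisubstituted alkenes and the carbinol centre.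

Step 15
Reactants: 22 (3R,5Z,9E,13E,17E)-1,19-bis(tert-butyldimethylsilyloxy)-3-hydroxy-10,14,18-trimethyl-6-[(triisopropylsilyloxy)methyl]nonadeca-5,9,13,17-tetraen-2-one
Product: 24 (5R)-4-[(tert-butyldimethylsilyloxy)methyl]-5-{(2Z,6E,10E,14E)-16-(tert-butyldimethylsilyloxy)-7,11,15-trimethyl-3-[(triisopropylsilyloxy)methyl]hexadeca-2,6,10,14-tetraen-1-yl}furan-2(5H)-one, via phosphoranylidene acetate ester 23 (not isolated)
Conditions: Ph3P=C=C=O, toluene, 90 °C
Reagents that add atoms: (triphenylphosphoranylidene)ketene, O=C=C=P(c1ccccc1)(c1ccccc1)c1ccccc1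
Why: Ketene-ylide cascade: the only free hydroxyl adds to the cumulated ylide to give ester ylide 23, whose intramolecular Wittig reaction with the adjacent ketone closes the five-membered butenolide under neutral conditions that leave the C5 stereocentre untouched.

Step 16
Reactants: 24 (5R)-4-[(tert-butyldimethylsilyloxy)methyl]-5-{(2Z,6E,10E,14E)-16-(tert-butyldimethylsilyloxy)-7,11,15-trimethyl-3-[(triisopropylsilyloxy)methyl]hexadeca-2,6,10,14-tetraen-1-yl}furan-2(5H)-one
Product: 25 Hippolide F, (5R)-4-(hydroxymethyl)-5-[(2Z,6E,10E,14E)-16-hydroxy-3-(hydroxymethyl)-7,11,15-trimethylhexadeca-2,6,10,14-tetraen-1-yl]furan-2(5H)-one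
Conditions: HF·pyridine, pyridine, THF, 0 °C to rt
Reagents that add atoms: none
Why: Fluoride-mediated desilylation under buffered, mildly acidic conditions removes all three silyl ethers and avoids the base-induced γ-deprotonation that would racemise C5 of the butenolide.

**Compound list**

1 | (2E,6E)-farnesol | CC(C)=CCC/C(C)=C/CC/C(C)=C/CO | starting material
2 | (2E,6E)-farnesyl acetate | CC(C)=CCC/C(C)=C/CC/C(C)=C/COC(C)=O | intermediate
3 | (2E,6E,10E)-12-hydroxy-3,7,11-trimethyldodeca-2,6,10-trien-1-yl acetate | C/C(CO)=C\CC/C(C)=C/CC/C(C)=C/COC(C)=O | intermediate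
4 | (2E,6E,10E)-12-(tert-butyldimethylsilyloxy)-3,7,11-trimethyldodeca-2,6,10-trien-1-yl acetate | C/C(CO[Si](C)(C)C(C)(C)C)=C\CC/C(C)=C/CC/C(C)=C/COC(C)=O | intermediate
5 | (2E,6E,10E)-12-(tert-butyldimethylsilyloxy)-3,7,11-trimethyldodeca-2,6,10-trien-1-ol | C/C(CO[Si](C)(C)C(C)(C)C)=C\CC/C(C)=C/CC/C(C)=C/CO | intermediate
6 | (2E,6E,10E)-12-(tert-butyldimethylsilyloxy)-3,7,11-trimethyldodeca-2,6,10-trienal | C/C(CO[Si](C)(C)C(C)(C)C)=C\CC/C(C)=C/CC/C(C)=C/C=O | intermediate
7 | tert-butyldimethylsilyl ether of (2E,6E,10E)-2,6,10-trimethyltrideca-2,6,10,12-tetraen-1-ol | C/C(CO[Si](C)(C)C(C)(C)C)=C\CC/C(C)=C/CC/C(C)=C/C=C | intermediate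
8 | 9-[(3E,7E,11E)-13-(tert-butyldimethylsilyloxy)-4,8,12-trimethyltrideca-3,7,11-trien-1-yl]-9-borabicyclo[3.3.1]nonane | C/C(CO[Si](C)(C)C(C)(C)C)=C\CC/C(C)=C/CC/C(C)=C/CCB1C2CCCC1CCC2 | intermediate (not isolated)
9 | (3E,7E,11E)-13-(tert-butyldimethylsilyloxy)-4,8,12-trimethyltrideca-3,7,11-trien-1-ol | C/C(CO[Si](C)(C)C(C)(C)C)=C\CC/C(C)=C/CC/C(C)=C/CCO | intermediate
10 | (3E,7E,11E)-13-(tert-butyldimethylsilyloxy)-1-iodo-4,8,12-trimethyltrideca-3,7,11-triene | C/C(CO[Si](C)(C)C(C)(C)C)=C\CC/C(C)=C/CC/C(C)=C/CCI | intermediate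
11 | 2,2-dimethoxypropane-1,3-diol | COC(CO)(CO)OC | starting material
12 | 3-(tert-butyldimethylsilyloxy)-2,2-dimethoxypropan-1-ol | COC(CO)(OC)CO[Si](C)(C)C(C)(C)C | intermediate
13 | 3-(tert-butyldimethylsilyloxy)-2,2-dimethoxypropanal | COC(C=O)(OC)CO[Si](C)(C)C(C)(C)C | intermediate
14 | 2-{[(3R)-1-(tert-butyldimethylsilyloxy)-2,2-dimethoxyhex-5-yn-3-yl]oxy}-4,4,5,5-tetramethyl-1,3,2-dioxaborolane | C#CC[C@@H](OB1OC(C)(C)C(C)(C)O1)C(OC)(OC)CO[Si](C)(C)C(C)(C)C | intermediate (not isolated)
15 | (3R)-1-(tert-butyldimethylsilyloxy)-2,2-dimethoxyhex-5-yn-3-ol | C#CC[C@@H](O)C(OC)(OC)CO[Si](C)(C)C(C)(C)C | intermediate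
16 | (2R)-2-[2-(tert-butyldimethylsilyloxy)-1,1-dimethoxyethyl]-2,3-dihydrofuran | COC(OC)(CO[Si](C)(C)C(C)(C)C)[C@H]1CC=CO1 | intermediate
17 | [(3E,7E,11E)-13-(tert-butyldimethylsilyloxy)-4,8,12-trimethyltrideca-3,7,11-trien-1-yl]lithium | C/C(CO[Si](C)(C)C(C)(C)C)=C\CC/C(C)=C/CC/C(C)=C/CC[Li] | intermediate (not isolated)
18 | (2R)-2-[2-(tert-butyldimethylsilyloxy)-1,1-dimethoxyethyl]-5-lithio-2,3-dihydrofuran | COC(OC)(CO[Si](C)(C)C(C)(C)C)[C@H]1CC=C([Li])O1 | intermediate (not isolated)
19 | lithium alkyl(alkenyl)cuprate from 17, CuBr·SMe2 and 18 | [Li+].C/C(CO[Si](C)(C)C(C)(C)C)=C\CC/C(C)=C/CC/C(C)=C/CC[Cu-]C1=CC[C@H](C(OC)(OC)CO[Si](C)(C)C(C)(C)C)O1 | intermediate (not isolated)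
20 | ring-opened (Z)-alkenylcopper lithium alkoxide (copper on C6, lithium alkoxide on C3 of the nonadecatetraene chain) | C/C(CO[Si](C)(C)C(C)(C)C)=C\CC/C(C)=C/CC/C(C)=C/CC/C([Cu])=C/C[C@@H](O[Li])C(OC)(OC)CO[Si](C)(C)C(C)(C)C | intermediate (not isolated)
21 | (3R,5Z,9E,13E,17E)-1,19-bis(tert-butyldimethylsilyloxy)-2,2-dimethoxy-10,14,18-trimethyl-6-[(triisopropylsilyloxy)methyl]nonadeca-5,9,13,17-tetraen-3-ol | C/C(CO[Si](C)(C)C(C)(C)C)=C\CC/C(C)=C/CC/C(C)=C/CC/C(CO[Si](C(C)C)(C(C)C)C(C)C)=C/C[C@@H](O)C(OC)(OC)CO[Si](C)(C)C(C)(C)C | intermediate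
22 | (3R,5Z,9E,13E,17E)-1,19-bis(tert-butyldimethylsilyloxy)-3-hydroxy-10,14,18-trimethyl-6-[(triisopropylsilyloxy)methyl]nonadeca-5,9,13,17-tetraen-2-one | C/C(CO[Si](C)(C)C(C)(C)C)=C\CC/C(C)=C/CC/C(C)=C/CC/C(CO[Si](C(C)C)(C(C)C)C(C)C)=C/C[C@@H](O)C(=O)CO[Si](C)(C)C(C)(C)C | intermediate
23 | (triphenylphosphoranylidene)acetate ester of 22 | C/C(CO[Si](C)(C)C(C)(C)C)=C\CC/C(C)=C/CC/C(C)=C/CC/C(CO[Si](C(C)C)(C(C)C)C(C)C)=C/C[C@@H](OC(=O)C=P(c1ccccc1)(c1ccccc1)c1ccccc1)C(=O)CO[Si](C)(C)C(C)(C)C | intermediate (not isolated)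
24 | (5R)-4-[(tert-butyldimethylsilyloxy)methyl]-5-{(2Z,6E,10E,14E)-16-(tert-butyldimethylsilyloxy)-7,11,15-trimethyl-3-[(triisopropylsilyloxy)methyl]hexadeca-2,6,10,14-tetraen-1-yl}furan-2(5H)-one | C/C(CO[Si](C)(C)C(C)(C)C)=C\CC/C(C)=C/CC/C(C)=C/CC/C(CO[Si](C(C)C)(C(C)C)C(C)C)=C/C[C@H]1OC(=O)C=C1CO[Si](C)(C)C(C)(C)C | intermediate
25 | Hippolide F, (5R)-4-(hydroxymethyl)-5-[(2Z,6E,10E,14E)-16-hydroxy-3-(hydroxymethyl)-7,11,15-trimethylhexadeca-2,6,10,14-tetraen-1-yl]furan-2(5H)-one | C/C(=C\CC/C(C)=C/CC/C(C)=C/CC/C(=C/C[C@H]1OC(=O)C=C1CO)CO)CO | target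

**Step count and risks**

Total step count: 16. Longest linear sequence: 12 steps (steps 1–8, then 13–16, from (2E,6E)-farnesol).

Steps most likely to fail:

1. Step 13. After the metalate shift, C-alkylation of the alkenylcopper by the α-chloro ether may be outrun by protonation or by O-alkylation of the neighbouring alkoxide. The fallback sets out from 10 and 16 and runs the same lithiation, cuprate formation and rearrangement, but quenches the alkenylcopper with I2, the classical electrophile for such species. This should give the (Z)-alkenyl iodide F1. Stille coupling of F1 with Bu3SnCH2OH [Pd(PPh3)4, zerovalent palladium, toluene, 90 °C] should give the diol F2. Selective silylation of its primary allylic hydroxyl (i-Pr3SiCl, imidazole, CH2Cl2, 0 °C) comes back to the route at 21.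

2. Step 14. Hydrolysis of the doubly α-oxygenated ketal is slow, so acid-mediated loss of the primary silyl ethers, or enediol-mediated epimerisation of the carbinol centre, may compete. The fallback sets out from 21. Esterification with diethylphosphonoacetic acid (DCC, DMAP, CH2Cl2) should give the phosphonoacetate F3. Because desilylation is now wanted, stronger acid can be used: aqueous HCl in THF should cleave the ketal and all three silyl ethers to the keto phosphonate triol F4. An intramolecular Horner–Wadsworth–Emmons reaction (LiCl, i-Pr2NEt, MeCN, rt) then closes the butenolide in the presence of the free hydroxyls and comes back to the route at 25.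

3. Step 11. Uncatalysed background allenylboration of the activated α,α-dialkoxy aldehyde, or a poor fit of its quaternary centre in the catalyst pocket, may give poor facial selectivity. The fallback sets out from 13. Corey–Chaykovsky epoxidation (Me3SI, KOtBu, DMSO) should give the racemic epoxide F5. Hydrolytic kinetic resolution with the chiral (salen)Co(OAc) complex (trivalent cobalt; salen = N,N′-bis(3,5-di-tert-butylsalicylidene)-1,2-cyclohexanediamine dianion) and 0.55 equiv of water should leave the (R)-epoxide F6 and convert the other enantiomer into the (S)-diol F7, which is separated. Opening of F6 at its CH2 terminus with lithium acetylide–ethylenediamine complex in DMSO comes back to the route at 15.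

Further compounds
F1 | step 13 | (3R,5Z,9E,13E,17E)-1,19-bis(tert-butyldimethylsilyloxy)-6-iodo-2,2-dimethoxy-10,14,18-trimethylnonadeca-5,9,13,17-tetraen-3-ol | C/C(CO[Si](C)(C)C(C)(C)C)=C\CC/C(C)=C/CC/C(C)=C/CC/C(I)=C/C[C@@H](O)C(OC)(OC)CO[Si](C)(C)C(C)(C)C
F2 | step 13 | (3R,5Z,9E,13E,17E)-1,19-bis(tert-butyldimethylsilyloxy)-6-(hydroxymethyl)-2,2-dimethoxy-10,14,18-trimethylnonadeca-5,9,13,17-tetraen-3-ol | C/C(CO[Si](C)(C)C(C)(C)C)=C\CC/C(C)=C/CC/C(C)=C/CC/C(CO)=C/C[C@@H](O)C(OC)(OC)CO[Si](C)(C)C(C)(C)C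
F3 | step 14 | (diethoxyphosphoryl)acetate ester of 21 | C/C(CO[Si](C)(C)C(C)(C)C)=C\CC/C(C)=C/CC/C(C)=C/CC/C(CO[Si](C(C)C)(C(C)C)C(C)C)=C/C[C@@H](OC(=O)CP(=O)(OCC)OCC)C(OC)(OC)CO[Si](C)(C)C(C)(C)C
F4 | step 14 | (3R,5Z,9E,13E,17E)-1,19-dihydroxy-6-(hydroxymethyl)-10,14,18-trimethyl-2-oxononadeca-5,9,13,17-tetraen-3-yl (diethoxyphosphoryl)acetate | C/C(CO)=C\CC/C(C)=C/CC/C(C)=C/CC/C(CO)=C/C[C@@H](OC(=O)CP(=O)(OCC)OCC)C(=O)CO
F5 | step 11 | racemic tert-butyl[2,2-dimethoxy-2-(oxiran-2-yl)ethoxy]dimethylsilane | COC(OC)(CO[Si](C)(C)C(C)(C)C)C1CO1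
F6 | step 11 | tert-butyl{2,2-dimethoxy-2-[(2R)-oxiran-2-yl]ethoxy}dimethylsilane | COC(OC)(CO[Si](C)(C)C(C)(C)C)[C@H]1CO1
F7 | step 11 | (2S)-4-(tert-butyldimethylsilyloxy)-3,3-dimethoxybutane-1,2-diol | COC(OC)(CO[Si](C)(C)C(C)(C)C)[C@@H](O)CO
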